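Ring B of the quinone is opened at C2=C3: the methyl-bearing C2 and the chain-bearing C3 each sit alpha to an aryl ketone (C1=O on C8a beside the C8 methyl, C4=O on C4a). In one operation, CuCl2 oxidation of the bis(lithium enolate) of a 1,2-diacylbenzene joins these two alpha carbons, closing ring B as its 2,3-dihydro form; tautomerization and mild oxidation then give the quinone. The precursor is 3-methyl-2-propanoylphenyl ketone 19 carrying the all-E hexaprenyl chain lengthened by CH2C(=O); it is assembled from a C32 morpholine amide (two farnesyl units joined by sulfone alkylation) and an unprotected lithio alkoxide derived from 2-bromo-6-methylbenzaldehyde.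

Key step: step 12

Remark 1: ring positions follow the numbering in which C1 is the carbonyl flanked by the methyl-bearing C2 and by C8a (C8 carries the aryl methyl), C3 carries the chain and C4 is the second carbonyl; ring A is the benzene ring and ring B the quinone ring.
Remark 2: the target has no stereocentre; its stereochemistry is five E double bonds, four taken from the two farnesyl building blocks and one set in step 2; compounds 8, 16 and 18 are racemates and 21 is a diastereomer mixture, and all these centres disappear along the route.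
Remark 3: hydroxy ketone 18 is drawn open-chain; it may equilibrate with its five-membered cyclic hemiketal, which reacts through the open form in step 11.

Step 1
Reactants: 1 (2E,6E)-farnesol
Product: 2 benzyl (2E,6E)-3,7,11-trimethyldodeca-2,6,10-trien-1-yl ether
Conditions: NaH, BnBr, n-Bu4NI (cat.), THF, 0 °C to rt
Reagents that add atoms: benzyl bromide, BrCc1ccccc1
Why: Williamson ether synthesis (SN2 of the primary allylic alkoxide on benzyl bromide) leaves both E double bonds untouched and installs a group that withstands the allylic oxidation and carbanion chemistry ahead and is removed later together with the sulfone.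

Step 2
Reactants: 2 benzyl (2E,6E)-farnesyl ether
Product: 3 (2E,6E,10E)-12-(benzyloxy)-2,6,10-trimethyldodeca-2,6,10-trien-1-ol
Conditions: SeO2 (cat.), t-BuOOH, salicylic acid (cat.), CH2Cl2, 0 °C to rt
Reagents that add atoms: tert-butyl hydroperoxide, CC(C)(C)OO; selenium dioxide, O=[Se]=O (catalytic oxygen carrier)
Why: Riley-type allylic oxidation (ene reaction followed by [2,3]-sigmatropic shift) should attack the most electron-rich and least hindered terminal trisubstituted alkene and hydroxylate the methyl group trans to the chain, so that this double bond becomes E-configured and no stereocentre is formed.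

Step 3
Reactants: 3 (2E,6E,10E)-12-(benzyloxy)-2,6,10-trimethyldodeca-2,6,10-trien-1-ol
Product: 4 benzyl (2E,6E,10E)-12-bromo-3,7,11-trimethyldodeca-2,6,10-trien-1-yl ether
Conditions: PBr3, pyridine (cat.), Et2O, −10 °C
Reagents that add atoms: phosphorus tribromide, BrP(Br)Br
Why: Bromination of a primary allylic alcohol with PBr3 is an SN2 displacement of the intermediate phosphite at the primary carbon, which keeps the E geometry, and the bromide is used at once.

Step 4
Reactants: 5 (2E,6E)-farnesyl bromide
Product: 6 (2E,6E)-farnesyl p-tolyl sulfone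
Conditions: p-TolSO2Na, DMF, rt
Reagents that add atoms: sodium p-toluenesulfinate, Cc1ccc(cc1)S(=O)[O-].[Na+]
Why: S-alkylation of the sulfinate by the primary allylic bromide (SN2) gives the allylic sulfone with unchanged double-bond geometry.

Step 5
Reactants: 6 (2E,6E)-farnesyl p-tolyl sulfone; 4 benzyl (2E,6E,10E)-12-bromo-3,7,11-trimethyldodeca-2,6,10-trien-1-yl ether
Product: 8 benzyl (2E,6E,10E,14E,18E)-3,7,11,15,19,23-hexamethyl-13-(p-tolylsulfonyl)tetracosa-2,6,10,14,18,22-hexaen-1-yl ether (racemic at C13), via lithiated sulfone 7 (not isolated)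
Conditions: n-BuLi, THF–DMPU, −78 °C; then 4, −78 to −20 °C
Reagents that add atoms: none
Why: Biellmann-type allylic sulfone alkylation joins the alpha carbon of the sulfonyl-stabilized carbanion to the primary allylic bromide by SN2 with retention of all double-bond geometries, and the new sulfonyl-bearing stereocentre forms as a racemate that is erased in step 6.

Step 6
Reactants: 8 benzyl 13-(p-tolylsulfonyl)hexaprenyl ether
Product: 9 all-E-hexaprenol, (2E,6E,10E,14E,18E)-3,7,11,15,19,23-hexamethyltetracosa-2,6,10,14,18,22-hexaen-1-ol
Conditions: Li, EtNH2–THF, −78 °C; then NH4Cl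
Reagents that add atoms: none
Why: Benkeser-type dissolving-metal reduction cleaves the allylic C–S bond and the benzylic C–O bond in one operation at low temperature, where the isolated trisubstituted alkenes are not reduced and protonation of the allyl anion at its less substituted end keeps the neighbouring E double bond in place.

Step 7
Reactants: 9 all-E-hexaprenol
Product: 10 all-E-hexaprenyl bromide, (2E,6E,10E,14E,18E)-1-bromo-3,7,11,15,19,23-hexamethyltetracosa-2,6,10,14,18,22-hexaene
Conditions: PBr3, pyridine (cat.), Et2O, −10 °C
Reagents that add atoms: phosphorus tribromide, BrP(Br)Br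
Why: SN2 bromination of the primary allylic alcohol with PBr3 preserves the C2=C3 geometry, and the sensitive bromide is carried on crude.

Step 8
Reactants: 11 N-acetylmorpholine; 10 all-E-hexaprenyl bromide
Product: 13 (4E,8E,12E,16E,20E)-5,9,13,17,21,25-hexamethyl-1-(morpholin-4-yl)hexacosa-4,8,12,16,20,24-hexaen-1-one, via lithium amide enolate 12 (not isolated)
Conditions: LiN(i-Pr)2, THF, −78 °C; then 10, −78 to 0 °C
Reagents that add atoms: none
Why: Alkylation of a tertiary amide lithium enolate by a primary allylic bromide is an SN2 reaction at C1 of the chain (attack at the fully substituted C3 is disfavoured), so the chain geometry is kept and the two-carbon acyl extension is added in one step.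

Step 9
Reactants: 14 2-bromo-6-methylbenzaldehyde; 15 ethylmagnesium bromide
Product: 16 1-(2-bromo-6-methylphenyl)propan-1-ol (racemic)
Conditions: THF, −20 to 0 °C; then aq. NH4Cl
Reagents that add atoms: none
Why: Grignard addition to the aldehyde gives the secondary benzylic alcohol as a racemate, which is acceptable because this carbinol becomes a ketone in step 11.

Step 10
Reactants: 16 1-(2-bromo-6-methylphenyl)propan-1-ol; 13 C32 morpholine amide
Product: 18 (4E,8E,12E,16E,20E)-1-[2-(1-hydroxypropyl)-3-methylphenyl]-5,9,13,17,21,25-hexamethylhexacosa-4,8,12,16,20,24-hexaen-1-one (racemic), via dilithio alkoxide 17 (not isolated)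
Conditions: n-BuLi (2.1 equiv), THF, −78 °C; then 13, −78 to 0 °C; then aq. NH4Cl
Reagents that add atoms: none
Why: Deprotonation of the hydroxyl and bromine–lithium exchange give an aryllithium whose neighbouring lithium alkoxide needs no protecting group, and acylation of this organolithium by the tertiary amide stops at the tetrahedral adduct until work-up so that over-addition is excluded, while the existing carbinol centre stays racemic.

Step 11
Reactants: 18 hydroxy ketone
Product: 19 (4E,8E,12E,16E,20E)-5,9,13,17,21,25-hexamethyl-1-(3-methyl-2-propanoylphenyl)hexacosa-4,8,12,16,20,24-hexaen-1-one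
Conditions: Dess–Martin periodinane, pyridine, CH2Cl2, 0 °C to rt
Reagents that add atoms: none
Why: Dess–Martin oxidation of the secondary benzylic alcohol under buffered conditions gives the 1,2-diacylbenzene without touching the hexaene chain and without exposing the diketone to base-induced aldol closure, and it removes the only stereocentre.

Step 12
Reactants: 19 1,2-diacylbenzene
Product: 21 2,8-dimethyl-3-[(2E,6E,10E,14E,18E)-3,7,11,15,19,23-hexamethyltetracosa-2,6,10,14,18,22-hexaen-1-yl]-2,3-dihydronaphthalene-1,4-dione (cis and trans racemates), via bis(lithium enolate) 20 (not isolated)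
Conditions: LiN(i-Pr)2 (2.3 equiv), THF, −78 °C, slow addition of 19, then −40 °C; CuCl2 (2.3 equiv), DMF, high dilution, −78 to 0 °C
Reagents that add atoms: none
Why: Two equivalents of lithium diisopropylamide remove a hydrogen from the only enolizable side of each ketone (the propanoyl CH2 and the chain CH2 next to the second carbonyl) to give bis(enolate) 20, and one-electron oxidation of one enolate by divalent copper (CuCl2) produces an alpha-keto radical (or its copper-bound equivalent) that bonds to the alpha carbon of the neighbouring enolate, after which a second CuCl2 oxidizes the resulting ketyl to the second carbonyl. The closest known reaction type is the CuCl2-mediated oxidative coupling of ketone lithium enolates to 1,4-diketones, including its intramolecular use on diketone bis-enolates to give cyclic 1,4-diketones. Ring B closes as a six-membered ring in a 6-endo-trig mode, since both carbons of the accepting enolate double bond end up inside the new ring. The two new stereocentres at C2 and C3 are not controlled (the trans isomer is expected to be favoured on steric grounds and the two can interconvert through the enol), which is immaterial because both carbons become sp2 in step 13. The step needs C2–C3 bond formation to win over aldol attack of a half-enolized diketone on its other ketone, over intermolecular coupling and over chlorine transfer from CuCl2: the ortho placement of the two acyl groups on ring A holds the two enolate carbons within bonding distance, each ketone can enolize on one side only, and slow addition of 19 into excess base at −78 °C followed by dilution ensures that no free ketone coexists with enolate when the oxidant arrives. Any material that is oxidized further in the flask is already the target and is carried into step 13 unchanged.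

Step 13
Reactants: 21 2,3-dihydronaphthalene-1,4-dione
Product: 23 2,8-dimethyl-3-[(2E,6E,10E,14E,18E)-3,7,11,15,19,23-hexamethyltetracosa-2,6,10,14,18,22-hexaen-1-yl]naphthalene-1,4-dione, via naphthohydroquinone 22 (not isolated)
Conditions: Et3N, degassed THF–MeOH, rt; then Ag2O, rt, dark
Reagents that add atoms: none
Why: Amine-catalysed keto–enol tautomerization converts both diastereomers of the dihydro-dione into the aromatic naphthalene-1,4-diol, erasing both stereocentres, and Ag2O then performs a standard hydroquinone-to-quinone oxidation under conditions that leave the skipped polyene untouched.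

Compound list
1 | (2E,6E)-farnesol | CC(C)=CCC/C(C)=C/CC/C(C)=C/CO | starting material
2 | benzyl (2E,6E)-3,7,11-trimethyldodeca-2,6,10-trien-1-yl ether | CC(C)=CCC/C(C)=C/CC/C(C)=C/COCc1ccccc1 | intermediate
3 | (2E,6E,10E)-12-(benzyloxy)-2,6,10-trimethyldodeca-2,6,10-trien-1-ol | OC/C(C)=C/CC/C(C)=C/CC/C(C)=C/COCc1ccccc1 | intermediate
4 | benzyl (2E,6E,10E)-12-bromo-3,7,11-trimethyldodeca-2,6,10-trien-1-yl ether | BrC/C(C)=C/CC/C(C)=C/CC/C(C)=C/COCc1ccccc1 | intermediate
5 | (2E,6E)-farnesyl bromide | CC(C)=CCC/C(C)=C/CC/C(C)=C/CBr | starting material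
6 | (2E,6E)-farnesyl p-tolyl sulfone | CC(C)=CCC/C(C)=C/CC/C(C)=C/CS(=O)(=O)c1ccc(C)cc1 | intermediate
7 | alpha-lithiated farnesyl p-tolyl sulfone (not isolated) | CC(C)=CCC/C(C)=C/CC/C(C)=C/C([Li])S(=O)(=O)c1ccc(C)cc1 | intermediate
8 | benzyl (2E,6E,10E,14E,18E)-3,7,11,15,19,23-hexamethyl-13-(p-tolylsulfonyl)tetracosa-2,6,10,14,18,22-hexaen-1-yl ether, racemic | CC(C)=CCC/C(C)=C/CC/C(C)=C/C(C/C(C)=C/CC/C(C)=C/CC/C(C)=C/COCc1ccccc1)S(=O)(=O)c1ccc(C)cc1 | intermediate
9 | all-E-hexaprenol | CC(C)=CCC/C(C)=C/CC/C(C)=C/CC/C(C)=C/CC/C(C)=C/CC/C(C)=C/CO | intermediate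
10 | all-E-hexaprenyl bromide | CC(C)=CCC/C(C)=C/CC/C(C)=C/CC/C(C)=C/CC/C(C)=C/CC/C(C)=C/CBr | intermediate
11 | N-acetylmorpholine | CC(=O)N1CCOCC1 | starting material
12 | lithium enolate of N-acetylmorpholine (not isolated) | C=C(O[Li])N1CCOCC1 | intermediate
13 | (4E,8E,12E,16E,20E)-5,9,13,17,21,25-hexamethyl-1-(morpholin-4-yl)hexacosa-4,8,12,16,20,24-hexaen-1-one | CC(C)=CCC/C(C)=C/CC/C(C)=C/CC/C(C)=C/CC/C(C)=C/CC/C(C)=C/CCC(=O)N1CCOCC1 | intermediate
14 | 2-bromo-6-methylbenzaldehyde | Cc1cccc(Br)c1C=O | starting material
15 | ethylmagnesium bromide | CC[Mg]Br | starting material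
16 | 1-(2-bromo-6-methylphenyl)propan-1-ol, racemic | CCC(O)c1c(C)cccc1Br | intermediate
17 | lithium 1-(2-lithio-6-methylphenyl)propan-1-olate (not isolated) | CCC(O[Li])c1c(C)cccc1[Li] | intermediate
18 | (4E,8E,12E,16E,20E)-1-[2-(1-hydroxypropyl)-3-methylphenyl]-5,9,13,17,21,25-hexamethylhexacosa-4,8,12,16,20,24-hexaen-1-one, racemic | CC(C)=CCC/C(C)=C/CC/C(C)=C/CC/C(C)=C/CC/C(C)=C/CC/C(C)=C/CCC(=O)c1cccc(C)c1C(O)CC | intermediate
19 | (4E,8E,12E,16E,20E)-5,9,13,17,21,25-hexamethyl-1-(3-methyl-2-propanoylphenyl)hexacosa-4,8,12,16,20,24-hexaen-1-one | CC(C)=CCC/C(C)=C/CC/C(C)=C/CC/C(C)=C/CC/C(C)=C/CC/C(C)=C/CCC(=O)c1cccc(C)c1C(=O)CC | intermediate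
20 | bis(lithium enolate) of 19 (not isolated, enolate geometry undefined) | CC(C)=CCC/C(C)=C/CC/C(C)=C/CC/C(C)=C/CC/C(C)=C/CC/C(C)=C/CC=C(O[Li])c1cccc(C)c1C(O[Li])=CC | intermediate
21 | 2,8-dimethyl-3-[(2E,6E,10E,14E,18E)-3,7,11,15,19,23-hexamethyltetracosa-2,6,10,14,18,22-hexaen-1-yl]-2,3-dihydronaphthalene-1,4-dione, cis and trans racemates | CC(C)=CCC/C(C)=C/CC/C(C)=C/CC/C(C)=C/CC/C(C)=C/CC/C(C)=C/CC1C(C)C(=O)c2c(C)cccc2C1=O | intermediate
22 | 2,8-dimethyl-3-[(2E,6E,10E,14E,18E)-3,7,11,15,19,23-hexamethyltetracosa-2,6,10,14,18,22-hexaen-1-yl]naphthalene-1,4-diol (not isolated) | CC(C)=CCC/C(C)=C/CC/C(C)=C/CC/C(C)=C/CC/C(C)=C/CC/C(C)=C/Cc1c(C)c(O)c2c(C)cccc2c1O | intermediate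
23 | 2,8-dimethyl-3-[(2E,6E,10E,14E,18E)-3,7,11,15,19,23-hexamethyltetracosa-2,6,10,14,18,22-hexaen-1-yl]naphthalene-1,4-dione (CID101244058) | CC(C)=CCC/C(C)=C/CC/C(C)=C/CC/C(C)=C/CC/C(C)=C/CC/C(C)=C/CC1=C(C)C(=O)c2c(C)cccc2C1=O | target

Total step count: 13.
Longest linear sequence: 11 steps (steps 1, 2, 3, 5, 6, 7, 8, 10, 11, 12, 13 from farnesol 1).

Steps most likely to fail

Step 12 (key step). Aldol closure of a half-enolized diketone onto its other ketone, intermolecular coupling or chlorine transfer from CuCl2 may outrun the intramolecular C–C coupling. Fallback: starting from 19, soft enolization with Me3SiOTf and Et3N (CH2Cl2, 0 °C), in which no free enolate is present, should give the bis(trimethylsilyl enol ether) F1. Oxidation of this compound with (NH4)2Ce(NO3)6 and NaHCO3 in MeCN at −30 °C, the known intramolecular oxidative coupling of bis(silyl enol ethers) through an enol ether radical cation, forms the same C2–C3 bond. The fallback rejoins the route at 21.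

Step 2. Poor site selectivity among the three trisubstituted alkenes and over-oxidation of the new carbinol may leave little of the terminal E-alcohol. Fallback: starting from 2, NBS in aqueous THF at 0 °C should add selectively to the terminal double bond to give the bromohydrin F2. K2CO3 in MeOH closes it to the terminal epoxide F3, and HIO4 in aqueous THF cleaves the epoxide to the aldehyde F4. Wittig olefination with ethyl 2-(triphenylphosphoranylidene)propanoate (CH2Cl2, rt) gives the E-configured unsaturated ester F5, and i-Bu2AlH (CH2Cl2, −78 °C) reduces it to the allylic alcohol. The fallback rejoins the route at 3.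

Step 10. Incomplete halogen–lithium exchange on the alkoxide, low solubility of the dilithio species, or proton transfer from the alpha position of the amide to the aryllithium may prevent clean acylation. Fallback: starting from 16, silylation with t-BuMe2SiOTf and 2,6-lutidine (CH2Cl2, 0 °C) gives the silyl ether F6. Bromine–lithium exchange with n-BuLi (THF, −78 °C) gives the monolithiated arene F7, which is acylated with amide 13 to give the keto silyl ether F8. n-Bu4NF in THF removes the silyl group. The fallback rejoins the route at 18.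

Further compounds
F1 | step 12 | bis(trimethylsilyl enol ether) of diketone 19 | CC(C)=CCC/C(C)=C/CC/C(C)=C/CC/C(C)=C/CC/C(C)=C/CC/C(C)=C/CC=C(O[Si](C)(C)C)c1cccc(C)c1C(O[Si](C)(C)C)=CC
F2 | step 2 | (6E,10E)-12-(benzyloxy)-3-bromo-2,6,10-trimethyldodeca-6,10-dien-2-ol, racemic | CC(C)(O)C(Br)CC/C(C)=C/CC/C(C)=C/COCc1ccccc1
F3 | step 2 | 3-[(3E,7E)-9-(benzyloxy)-3,7-dimethylnona-3,7-dien-1-yl]-2,2-dimethyloxirane, racemic | CC1(C)OC1CC/C(C)=C/CC/C(C)=C/COCc1ccccc1
F4 | step 2 | (4E,8E)-10-(benzyloxy)-4,8-dimethyldeca-4,8-dienal | O=CCC/C(C)=C/CC/C(C)=C/COCc1ccccc1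
F5 | step 2 | ethyl (2E,6E,10E)-12-(benzyloxy)-2,6,10-trimethyldodeca-2,6,10-trienoate | CCOC(=O)/C(C)=C/CC/C(C)=C/CC/C(C)=C/COCc1ccccc1
F6 | step 10 | [1-(2-bromo-6-methylphenyl)propoxy](tert-butyl)dimethylsilane, racemic | CCC(O[Si](C)(C)C(C)(C)C)c1c(C)cccc1Br
F7 | step 10 | tert-butyl[1-(2-lithio-6-methylphenyl)propoxy]dimethylsilane (not isolated) | CCC(O[Si](C)(C)C(C)(C)C)c1c(C)cccc1[Li]
F8 | step 10 | (4E,8E,12E,16E,20E)-1-[2-(1-{[tert-butyl(dimethyl)silyl]oxy}propyl)-3-methylphenyl]-5,9,13,17,21,25-hexamethylhexacosa-4,8,12,16,20,24-hexaen-1-one, racemic | CC(C)=CCC/C(C)=C/CC/C(C)=C/CC/C(C)=C/CC/C(C)=C/CC/C(C)=C/CCC(=O)c1cccc(C)c1C(CC)O[Si](C)(C)C(C)(C)C
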